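Compound numbers are fixed by the steps below and used in every section. Dihydrobenzofuran numbering: O1, C2, C3, C3a, C4–C7, C7a. Flavanone numbering: O1, C2, C3, C4, C4a, C5–C8, C8a. Ring A is the fused benzo ring, ring B the aryl group on C2.

## The problem

Target 16 is a 2,3-dihydro-1-benzofuran (ring O1–C2–C3–C3a–C7a fused to ring A). It carries a 4-hydroxyphenyl group (ring B) on C2, a 2,4-dihydroxybenzoyl group on C3, and a 3-(2,4-dihydroxyphenyl)-3-oxopropyl chain on C5, para to O1. C2 and C3 are both S, which places the aryl and aroyl groups trans.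

The connectivity is that of a chalcone joined through its α-carbon to the carbon ortho to the hydroxyl of a dihydrochalcone. No simple building block holds the C3–C3a bond next to the C2–O1 bond.

Only C2 needs an external chiral agent. C3 is benzylic and α to a ketone, so it equilibrates to the trans isomer and can be controlled by C2.

The same acidity is the main hazard. The C3 enolate can expel the O1 phenoxide (the reverse of an oxa-Michael closure) and so erase C2 as well. The C2–O1 bond, benzylic and para to the ring B oxygen, ionises in acid. Strong base and strong acid are therefore excluded once the ring exists, and the five phenols must be freed under neutral conditions.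

The two resorcinol ketones are identical, which invites one reagent for both.

The feature that opens the plan sits at C3. This carbon is bonded both to the ring A carbon C3a and to an exocyclic aryl-ketone carbon. That is exactly the pattern left when, in a 4-aryl-chroman-4-ol, the ring A carbon C4a shifts from C4 to C3. The five-membered ring O1–C2–C3–C3a–C7a is thus the six-membered heterocycle of a flavanone (O1–C2–C3–C4–C4a–C8a) with C4 pushed out of the ring as the aroyl carbonyl. Enantioenriched flavanones are readily made.

## Retrosynthesis

**16 from 15.** The cuts are the five O–CH2Ph bonds and the two C–H bonds of the chain CH2–CH2 (an E alkene in 15). Benzyl ethers leave by neutral hydrogenolysis. Methyl ethers would need a boron trihalide, which opens C2–O1, and silyl ethers release phenoxides, which invite the enolate ring opening. The alkene costs nothing: it is the trace of the Heck reaction and is saturated in the same operation. The forward step must spare the benzylic C2–O1 bond and both ketones.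

**15 from 11 and 2 (through 12, 13, 14).** Three bonds are cut: the ring bond C3–C3a, which is re-attached to the carbonyl carbon to give C4–C4a of a chroman-4-one, and both aryl–C(=O) bonds to the resorcinol rings. Three neighbouring cuts were weighed against this one:
- Acylating a protected resorcinol with a C3 carboxylic acid derivative of the finished ring needs acid, which ionises C2–O1.
- Adding an aryl-metal to a C3 ester or amide of the finished ring meets the acidic C3–H and ring opening.
- The oxidative contraction of 7 itself with trivalent iodine stops at the ester oxidation level, and migration of an electron-rich ring B competes.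

In the chosen cut one aryl nucleophile serves two sites: the C4 ketone and the chain N-methoxy-N-methylamide. C3 is set by a stereospecific shift. The precursor 11 has neither resorcinol ring and 2 is a one-step compound. The forward reaction must add 1,2 without enolisation, migrate the ring bond rather than the new aryl group, and leave the product ketone untouched.

**11 from 10 from 7.** The cuts are the S–O bond of the mesylate and then the C3–O bond. A Rubottom oxidation puts oxygen on C3 anti to the C2 aryl group without forming a free enolate. The chalcone epoxide route to 10 would need a phenol protection, an asymmetric epoxidation and an acid cyclisation. A C3 bromide as nucleofuge is held back as a fallback. The forward steps must give the 2,3-trans isomer and keep C2.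

**7 from 5 and 6.** The cut is the C2–aryl bond. A catalytic asymmetric conjugate addition of an arylboronic acid to the flat, achiral chromone sets the only stereocentre that needs a chiral agent. The oxa-Michael closure of a 2'-hydroxychalcone is reversible and harder to control. The catalyst must pick the chromone over the β-aryl acrylamide.

**5 from 3 and 4.** The cut is the aryl–vinyl bond, made by a Heck reaction of two commercial compounds. An alkylzinc coupling would give the saturated chain but needs a reagent made for the purpose.

**2 from 1.** The cuts are two O–benzyl bonds, made by Williamson etherification.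

## Roads not taken

**Alternative 1:** Cut C3–C3a and C2–O1 together, as in the likely biogenesis. The forward key step is one-electron oxidation (Ag2O, an anode, or a peroxidase with H2O2) of a mixture of isoliquiritigenin A1 and davidigenin A2. The α-carbon of the A1 radical couples with the carbon ortho to the hydroxyl of the A2 radical, and the phenol closes onto the quinone methide. The chosen plan is better for three reasons. The coupling partners are free radicals and the closure runs on an achiral quinone methide, so the skeleton of 16 would arise only as a racemate. Both homodimers and other coupling positions of A2 compete with the cross-coupling. The product, with five free phenols, is more easily oxidised than either partner.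

**Alternative 2:** Cut C2–C3. The forward key step is intramolecular carbene insertion of the aryl diazoacetate A3 into the benzylic ether C–H bond under Rh2(R-PTTL)4 (dirhodium tetrakis[N-phthaloyl-(R)-tert-leucinate]) to the cis ester A4, followed by epimerisation at C3. This is the route most chemists would draw first for an enantioenriched 2-aryl-2,3-dihydrobenzofuran. It ends at an ester. Turning the ester of A4 into the resorcinol ketone requires an aryl-metal to meet the acidic C3–H of the finished ring, or an acid-mediated acylation. Several steps are also needed to reach A3 (ether formation, aryl acetate, diazo transfer) before the chain is addressed. The chosen plan makes the ketone in the operation that makes the ring.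

**Alternative 3:** Cut O1–C7a. The racemic 2-aryl-1,3-diketone A5 would be reduced by asymmetric transfer hydrogenation with dynamic kinetic resolution (RuCl(p-cymene)[(S,S)-TsDPEN], HCO2H/Et3N) to the hydroxy ketone A6, and the ring closed by CuI-catalysed intramolecular O-arylation. The catalyst would have to tell two aryl ketones apart. The β-hydroxy ketone A6 is prone to retro-aldol cleavage and β-elimination under the basic coupling conditions. A5 itself needs a multi-step assembly around a hindered ortho-bromoaryl centre. The chosen plan sets C2 on a flat chromone in one catalytic step and never passes through an open-chain aldol.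

Key step: step 6

**Assumptions (remarks on the chemistry):**
- The SMILES is read as the (2S,3S)-trans isomer.
- In step 3 the aryl group is taken to be delivered to the enone face known for simple cyclic enones with this ligand class. If the first run gives the (2R) flavanone, the antipodal ligand is used and nothing else changes.
- The change of the C2 descriptor between 7 (S), 9–14 (R) and 15/16 (S) is a change of CIP ranking only; the C2 configuration in space is the same throughout.

## Route

Step 1
Reactants: 1 4-bromoresorcinol
Product: 2 2,4-bis(benzyloxy)-1-bromobenzene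
Conditions: BnBr (2.3 equiv), K2CO3, DMF, 60 °C
Reagents that add atoms: benzyl bromide BrCc1ccccc1
Why: Williamson etherification of both phenols (SN2 on benzyl bromide); the aryl bromide is inert and no stereocentre is involved.

Step 2
Reactants: 3 6-bromochromone; 4 N-methoxy-N-methylacrylamide
Product: 5 (E)-N-methoxy-N-methyl-3-(4-oxo-4H-chromen-6-yl)prop-2-enamide
Conditions: Pd(OAc)2 (2 mol%), P(o-tol)3 (4 mol%), Et3N, DMF, 90 °C
Reagents that add atoms: none
Why: Heck reaction: zerovalent palladium inserts into the C6–Br bond, the acrylamide inserts syn and syn β-hydride elimination gives the E alkene; the pyranone C2=C3 bond is far less reactive toward the aryl-palladium species than the terminal acrylamide, and a tertiary amine does not open the chromone.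

Step 3
Reactants: 5 (E)-N-methoxy-N-methyl-3-(4-oxo-4H-chromen-6-yl)prop-2-enamide; 6 4-(benzyloxy)phenylboronic acid
Product: 7 (E)-3-[(2S)-2-[4-(benzyloxy)phenyl]-4-oxo-3,4-dihydro-2H-chromen-6-yl]-N-methoxy-N-methylprop-2-enamide
Conditions: 6 (2 equiv), Pd(OCOCF3)2 (5 mol%), (R)-4-tert-butyl-2-(pyridin-2-yl)-4,5-dihydrooxazole [(R)-t-BuPyOx] (6 mol%), NH4PF6 (30 mol%), H2O (5 equiv), ClCH2CH2Cl, 60 °C
Reagents that add atoms: none
Why: Catalytic asymmetric conjugate addition of an arylboronic acid under divalent palladium: transmetalation gives a cationic aryl-palladium species that adds across C2=C3 of the chromone from the enantioface left open by the tert-butyl group of the ligand, and water protonates the palladium enolate, so C2 is set as S by the catalyst; the chromone, a cyclic s-trans enone, should react ahead of the β-aryl acrylamide, which is a poor acceptor for this catalyst.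

Step 4
Reactants: 7 (E)-3-[(2S)-2-[4-(benzyloxy)phenyl]-4-oxo-3,4-dihydro-2H-chromen-6-yl]-N-methoxy-N-methylprop-2-enamide
Product: 10 (E)-3-[(2R,3R)-2-[4-(benzyloxy)phenyl]-3-hydroxy-4-oxo-3,4-dihydro-2H-chromen-6-yl]-N-methoxy-N-methylprop-2-enamide, via silyl enol ether 8 (not isolated), via 3-silyloxy ketone 9 (not isolated)
Conditions: TMSOTf, Et3N, CH2Cl2, 0 °C; DMDO (1.1 equiv), acetone, −40 °C; citric acid, MeOH, 0 °C
Reagents that add atoms: dimethyldioxirane CC1(C)OO1; trimethylsilyl triflate C[Si](C)(C)OS(=O)(=O)C(F)(F)F (silyl group of 8 and 9 only)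
Why: Rubottom oxidation: soft enolisation gives 8 without a free enolate (so O1 is not expelled and C2 is kept), the dioxirane attacks the electron-rich enol ether (not the electron-poor acrylamide) on the face anti to the C2 aryl group, silyl migration gives 9 and mild acidic methanolysis frees the alcohol; C3 is thus set trans to the C2 aryl group (both equatorial), which is also the more stable epimer.

Step 5
Reactants: 10 (E)-3-[(2R,3R)-2-[4-(benzyloxy)phenyl]-3-hydroxy-4-oxo-3,4-dihydro-2H-chromen-6-yl]-N-methoxy-N-methylprop-2-enamide
Product: 11 (2R,3R)-2-[4-(benzyloxy)phenyl]-6-[(E)-3-[methoxy(methyl)amino]-3-oxoprop-1-en-1-yl]-4-oxo-3,4-dihydro-2H-chromen-3-yl methanesulfonate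
Conditions: MsCl, Et3N, CH2Cl2, −20 °C
Reagents that add atoms: methanesulfonyl chloride CS(=O)(=O)Cl
Why: Sulfonylation of the secondary alcohol through sulfene at low temperature; the C3–O bond is not touched, so the 2,3-trans configuration is retained, and the trans isomer has no antiperiplanar H2/mesylate pair for elimination to a flavone.

Step 6
Reactants: 11 (2R,3R)-2-[4-(benzyloxy)phenyl]-6-[(E)-3-[methoxy(methyl)amino]-3-oxoprop-1-en-1-yl]-4-oxo-3,4-dihydro-2H-chromen-3-yl methanesulfonate; 2 2,4-bis(benzyloxy)-1-bromobenzene
Product: 15 (E)-1-[2,4-bis(benzyloxy)phenyl]-3-[(2S,3S)-3-[2,4-bis(benzyloxy)benzoyl]-2-[4-(benzyloxy)phenyl]-2,3-dihydro-1-benzofuran-5-yl]prop-2-en-1-one, via aryllithium 12 (not isolated), via arylcerium dichloride 13 (not isolated), via bis-alkoxide 14 (not isolated)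
Conditions: 2 (2.2 equiv), n-BuLi, THF, −78 °C; CeCl3 (anhydrous), −78 °C; 11, −78 to −40 °C; Et3Al (3 equiv, toluene), −78 to 0 °C; aq. potassium sodium tartrate
Reagents that add atoms: n-butyllithium [Li]CCCC (lithium of 12 only); cerium trichloride Cl[Ce](Cl)Cl (cerium and chlorine of 13 and 14 only)
Why: Bromine–lithium exchange on 2 and transmetalation to trivalent cerium give the weakly basic nucleophile 13, which adds 1,2 to both carbonyl groups of 11: to the C4 ketone (expected from the equatorial direction, so that O4 is cis to the mesylate and the new aryl group trans) and to the unsaturated N-methoxy-N-methylamide, whose chelated tetrahedral adduct holds until work-up and then gives the enone; this is 14. Et3Al then binds the C4 alkoxide and the sulfonate, and the C4–C4a bond, which in the all-equatorial half-chair of 14 lies antiperiplanar to the C3–O bond, shifts from C4 to C3 as the mesylate leaves and C4 becomes the ketone carbon. The closest known reaction types are the organoaluminium-promoted semipinacol rearrangement of 2-sulfonyloxy carbinols, in which an aryl group migrates with inversion at the sulfonate carbon, and the oxidative contraction of flavanones to 2-aryl-2,3-dihydrobenzofuran-3-carboxylates, in which the same ring A carbon moves from C4 to C3. The dihydrofuran ring O1–C2–C3–C3a–C7a is closed by ring contraction, an intramolecular backside displacement at C3 by the ipso carbon through a bridged arenium state (formally 3-exo-tet). C2 is not touched and keeps the configuration from step 3; C3 is set by the inversion that the antiperiplanar shift imposes on the (3R) mesylate, which puts the aroyl group trans to the C2 aryl group, the arrangement also favoured at equilibrium. The carbinol centre C4 is destroyed, so both C4 epimers of 14 can converge on 15. The step needs ring-bond migration rather than migration of the exocyclic aryl group or epoxide closure: the C2 aryl group locks the conformer with an equatorial mesylate (the flipped form would set the C2 and C4 aryl groups syn-diaxial), and an O4 cis to the mesylate cannot reach the backside of C3. Completing both additions at low temperature before the aluminium reagent is added keeps the product ketone, whose C3–H is acidic, away from the nucleophile.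

Step 7
Reactants: 15 (E)-1-[2,4-bis(benzyloxy)phenyl]-3-[(2S,3S)-3-[2,4-bis(benzyloxy)benzoyl]-2-[4-(benzyloxy)phenyl]-2,3-dihydro-1-benzofuran-5-yl]prop-2-en-1-one
Product: 16 1-(2,4-dihydroxyphenyl)-3-[(2S,3S)-3-(2,4-dihydroxybenzoyl)-2-(4-hydroxyphenyl)-2,3-dihydro-1-benzofuran-5-yl]propan-1-one
Conditions: H2 (1 atm), Pd/C (10% palladium on carbon), EtOAc/MeOH, rt, stopped at the calculated uptake
Reagents that add atoms: none
Why: Heterogeneous hydrogenation saturates the enone C=C and cleaves the five benzyl ethers by hydrogenolysis under neutral conditions, so neither the acidic C3–H nor the C2–O1 bond meets base or acid; the 2-hydroxyaryl ketones that form are chelated and resist further reduction, and no stereocentre is touched.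

## Compound list

1 | 4-bromoresorcinol (4-bromobenzene-1,3-diol) | Oc1ccc(Br)c(O)c1 | starting material
2 | 2,4-bis(benzyloxy)-1-bromobenzene | Brc1ccc(OCc2ccccc2)cc1OCc1ccccc1 | intermediate
3 | 6-bromochromone (6-bromo-4H-chromen-4-one) | O=c1ccoc2ccc(Br)cc12 | starting material
4 | N-methoxy-N-methylacrylamide | C=CC(=O)N(C)OC | starting material
5 | (E)-N-methoxy-N-methyl-3-(4-oxo-4H-chromen-6-yl)prop-2-enamide | O=c1ccoc2ccc(/C=C/C(=O)N(C)OC)cc12 | intermediate
6 | 4-(benzyloxy)phenylboronic acid | OB(O)c1ccc(OCc2ccccc2)cc1 | starting material
7 | (E)-3-[(2S)-2-[4-(benzyloxy)phenyl]-4-oxo-3,4-dihydro-2H-chromen-6-yl]-N-methoxy-N-methylprop-2-enamide | O=C1C[C@@H](c2ccc(OCc3ccccc3)cc2)Oc2ccc(/C=C/C(=O)N(C)OC)cc12 | intermediate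
8 | (E)-3-[(2S)-2-[4-(benzyloxy)phenyl]-4-(trimethylsilyloxy)-2H-chromen-6-yl]-N-methoxy-N-methylprop-2-enamide (silyl enol ether, formed in the flask) | C[Si](C)(C)OC1=C[C@@H](c2ccc(OCc3ccccc3)cc2)Oc2ccc(/C=C/C(=O)N(C)OC)cc12 | intermediate
9 | (E)-3-[(2R,3R)-2-[4-(benzyloxy)phenyl]-4-oxo-3-(trimethylsilyloxy)-3,4-dihydro-2H-chromen-6-yl]-N-methoxy-N-methylprop-2-enamide (formed in the flask) | O=C1[C@H](O[Si](C)(C)C)[C@@H](c2ccc(OCc3ccccc3)cc2)Oc2ccc(/C=C/C(=O)N(C)OC)cc12 | intermediate
10 | (E)-3-[(2R,3R)-2-[4-(benzyloxy)phenyl]-3-hydroxy-4-oxo-3,4-dihydro-2H-chromen-6-yl]-N-methoxy-N-methylprop-2-enamide (2,3-trans) | O=C1[C@H](O)[C@@H](c2ccc(OCc3ccccc3)cc2)Oc2ccc(/C=C/C(=O)N(C)OC)cc12 | intermediate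
11 | (2R,3R)-2-[4-(benzyloxy)phenyl]-6-[(E)-3-[methoxy(methyl)amino]-3-oxoprop-1-en-1-yl]-4-oxo-3,4-dihydro-2H-chromen-3-yl methanesulfonate | O=C1[C@H](OS(C)(=O)=O)[C@@H](c2ccc(OCc3ccccc3)cc2)Oc2ccc(/C=C/C(=O)N(C)OC)cc12 | intermediate
12 | [2,4-bis(benzyloxy)phenyl]lithium (formed in the flask) | [Li]c1ccc(OCc2ccccc2)cc1OCc1ccccc1 | intermediate
13 | [2,4-bis(benzyloxy)phenyl]cerium dichloride (formed in the flask) | Cl[Ce](Cl)c1ccc(OCc2ccccc2)cc1OCc1ccccc1 | intermediate
14 | bis(dichlorocerium) alkoxide of (2R,3R,4S)-4-[2,4-bis(benzyloxy)phenyl]-2-[4-(benzyloxy)phenyl]-4-hydroxy-6-[(E)-3-[2,4-bis(benzyloxy)phenyl]-3-hydroxy-3-[methoxy(methyl)amino]prop-1-en-1-yl]-3,4-dihydro-2H-chromen-3-yl methanesulfonate (C4 epimer expected from equatorial attack; hemiaminal carbon not controlled; formed in the flask) | [C@@]1(O[Ce](Cl)Cl)(c2ccc(OCc3ccccc3)cc2OCc2ccccc2)[C@H](OS(C)(=O)=O)[C@@H](c2ccc(OCc3ccccc3)cc2)Oc2ccc(/C=C/C(O[Ce](Cl)Cl)(N(C)OC)c3ccc(OCc4ccccc4)cc3OCc3ccccc3)cc12 | intermediate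
15 | (E)-1-[2,4-bis(benzyloxy)phenyl]-3-[(2S,3S)-3-[2,4-bis(benzyloxy)benzoyl]-2-[4-(benzyloxy)phenyl]-2,3-dihydro-1-benzofuran-5-yl]prop-2-en-1-one | O=C(/C=C/c1ccc2c(c1)[C@H](C(=O)c1ccc(OCc3ccccc3)cc1OCc1ccccc1)[C@@H](c1ccc(OCc3ccccc3)cc1)O2)c1ccc(OCc2ccccc2)cc1OCc1ccccc1 | intermediate
16 | 1-(2,4-dihydroxyphenyl)-3-[(2S,3S)-3-(2,4-dihydroxybenzoyl)-2-(4-hydroxyphenyl)-2,3-dihydro-1-benzofuran-5-yl]propan-1-one | O=C(CCc1ccc2c(c1)[C@H](C(=O)c1ccc(O)cc1O)[C@@H](c1ccc(O)cc1)O2)c1ccc(O)cc1O | target

## Step count and least certain steps

Total step count: 7. Longest linear sequence: 6 steps (steps 2 to 7, from 3); step 1 is a one-step side branch that joins at step 6.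

**Step 6 (key step).** Three processes may spoil it.
- Addition to C4 from the axial direction gives the epimer with O4 trans to the mesylate, which can close to a 3,4-epoxide through the ring-flipped conformer instead of contracting.
- The electron-rich, doubly benzylic C4–O bond may ionise under the Lewis acid, with loss of the C3 proton, or O1 may take part in place of C4a.
- Aryl-cerium left over may attack or enolise the product ketone, with expulsion of O1.

The fallback gives up the sulfonate and uses an oxidative contraction. It sets out from 7. Reagent 13 (2.2 equiv, THF, −78 °C) adds to the C4 ketone and to the amide to give, after work-up, the 4-aryl-flavan-4-ol with the enone chain, carbinol F1. Pyridinium p-toluenesulfonate in toluene dehydrates it to the (2S)-2,4-diaryl-2H-chromene F2. [Hydroxy(tosyloxy)iodo]benzene in aqueous MeCN at 0 °C then places trivalent iodine on C3 anti to the C2 aryl group and water on C4, and the C4–C4a bond shifts to C3 with loss of iodobenzene. This is the oxidative ring contraction known for 1,2-dihydronaphthalenes and 2H-chromenes, with the same stereochemical course. The route is rejoined at 15; 10 and 11 are bypassed.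

**Step 3.** The aryl-palladium species may also add to the acrylamide side chain, the electron-rich boronic acid may be lost by protodeboronation before the sluggish chromone reacts, or facial selectivity may be lower than on simpler chromones. The fallback changes the order of bond formation so that the catalyst meets only one acceptor. It sets out from 3: the same conjugate addition of 6 to 3 gives (2S)-6-bromo-2-[4-(benzyloxy)phenyl]chroman-4-one F3. A Heck reaction of F3 with 4 under mild conditions (Pd[P(t-Bu)3]2, Cy2NMe, dioxane, rt), chosen so that the flavanone is not opened by base, then rejoins the route at 7.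

**Step 4.** The oxidant may also attack the side-chain alkene or a benzylic position, and the 2-aryl-2H-chromene 8 may lose C2 integrity by reversible electrocyclic ring opening if warmed or exposed to light. The fallback replaces the oxygen nucleofuge by bromine. It sets out from 7: the silyl enol ether 8 is treated with N-bromosuccinimide (THF, −78 °C), bromine entering anti to the C2 aryl group, to give the (2R,3R)-trans-3-bromoflavanone F4. Reagent 13 (2.2 equiv) adds as in step 6 to give, after work-up, the bromohydrin with the enone chain, F5. AgOTf with 2,6-di-tert-butylpyridine in CH2Cl2 then removes bromide while the C4–C4a bond shifts (halohydrin semipinacol ring contraction). The route is rejoined at 15.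

**Step 7.** Hydrogenolysis may go on to cleave the benzylic C2–O1 bond once the ring B phenol is free, or may reduce an aryl ketone, and removal of the two hindered ortho benzyl groups may lag. The fallback separates the two tasks and removes the benzyl groups without hydrogen. It sets out from 15: [(Ph3P)CuH]6 in toluene reduces only the enone C=C to the saturated pentabenzyl ether F6. BCl3 with pentamethylbenzene in CH2Cl2 at −78 °C then transfers the five benzyl groups to the scavenger and rejoins the route at 16.

## Further compounds

F1 | step 6 | (E)-1-[2,4-bis(benzyloxy)phenyl]-3-[(2S)-4-[2,4-bis(benzyloxy)phenyl]-2-[4-(benzyloxy)phenyl]-4-hydroxy-3,4-dihydro-2H-chromen-6-yl]prop-2-en-1-one (C4 epimers) | OC1(c2ccc(OCc3ccccc3)cc2OCc2ccccc2)C[C@@H](c2ccc(OCc3ccccc3)cc2)Oc2ccc(/C=C/C(=O)c3ccc(OCc4ccccc4)cc3OCc3ccccc3)cc12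
F2 | step 6 | (E)-1-[2,4-bis(benzyloxy)phenyl]-3-[(2S)-4-[2,4-bis(benzyloxy)phenyl]-2-[4-(benzyloxy)phenyl]-2H-chromen-6-yl]prop-2-en-1-one | O=C(/C=C/c1ccc2c(c1)C(c1ccc(OCc3ccccc3)cc1OCc1ccccc1)=C[C@@H](c1ccc(OCc3ccccc3)cc1)O2)c1ccc(OCc2ccccc2)cc1OCc1ccccc1
F3 | step 3 | (2S)-6-bromo-2-[4-(benzyloxy)phenyl]chroman-4-one | O=C1C[C@@H](c2ccc(OCc3ccccc3)cc2)Oc2ccc(Br)cc12
F4 | step 4 | (E)-3-[(2R,3R)-2-[4-(benzyloxy)phenyl]-3-bromo-4-oxo-3,4-dihydro-2H-chromen-6-yl]-N-methoxy-N-methylprop-2-enamide | O=C1[C@H](Br)[C@@H](c2ccc(OCc3ccccc3)cc2)Oc2ccc(/C=C/C(=O)N(C)OC)cc12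
F5 | step 4 | (E)-1-[2,4-bis(benzyloxy)phenyl]-3-[(2R,3R,4S)-4-[2,4-bis(benzyloxy)phenyl]-2-[4-(benzyloxy)phenyl]-3-bromo-4-hydroxy-3,4-dihydro-2H-chromen-6-yl]prop-2-en-1-one | [C@@]1(O)(c2ccc(OCc3ccccc3)cc2OCc2ccccc2)[C@H](Br)[C@@H](c2ccc(OCc3ccccc3)cc2)Oc2ccc(/C=C/C(=O)c3ccc(OCc4ccccc4)cc3OCc3ccccc3)cc12
F6 | step 7 | 1-[2,4-bis(benzyloxy)phenyl]-3-[(2S,3S)-3-[2,4-bis(benzyloxy)benzoyl]-2-[4-(benzyloxy)phenyl]-2,3-dihydro-1-benzofuran-5-yl]propan-1-one | O=C(CCc1ccc2c(c1)[C@H](C(=O)c1ccc(OCc3ccccc3)cc1OCc1ccccc1)[C@@H](c1ccc(OCc3ccccc3)cc1)O2)c1ccc(OCc2ccccc2)cc1OCc1ccccc1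
A1 | alternative 1 | isoliquiritigenin, (E)-1-(2,4-dihydroxyphenyl)-3-(4-hydroxyphenyl)prop-2-en-1-one | O=C(/C=C/c1ccc(O)cc1)c1ccc(O)cc1O
A2 | alternative 1 | davidigenin, 1-(2,4-dihydroxyphenyl)-3-(4-hydroxyphenyl)propan-1-one | O=C(CCc1ccc(O)cc1)c1ccc(O)cc1O
A3 | alternative 2 | methyl 2-[2-[[4-(benzyloxy)phenyl]methoxy]-5-bromophenyl]-2-diazoacetate | COC(=O)C(=[N+]=[N-])c1cc(Br)ccc1OCc1ccc(OCc2ccccc2)cc1
A4 | alternative 2 | methyl (2S,3R)-2-[4-(benzyloxy)phenyl]-5-bromo-2,3-dihydro-1-benzofuran-3-carboxylate (cis) | Brc1ccc2c(c1)[C@@H](C(=O)OC)[C@@H](c1ccc(OCc3ccccc3)cc1)O2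
A5 | alternative 3 | 3-[3-[1-[2,4-bis(benzyloxy)phenyl]-3-[4-(benzyloxy)phenyl]-1,3-dioxopropan-2-yl]-4-bromophenyl]-N-methoxy-N-methylpropanamide (racemic, labile centre) | CON(C)C(=O)CCc1ccc(Br)c(c1)C(C(=O)c1ccc(OCc2ccccc2)cc1)C(=O)c1ccc(OCc2ccccc2)cc1OCc1ccccc1
A6 | alternative 3 | 3-[3-[(2S,3S)-1-[2,4-bis(benzyloxy)phenyl]-3-[4-(benzyloxy)phenyl]-3-hydroxy-1-oxopropan-2-yl]-4-bromophenyl]-N-methoxy-N-methylpropanamide | CON(C)C(=O)CCc1ccc(Br)c(c1)[C@H](C(=O)c1ccc(OCc2ccccc2)cc1OCc1ccccc1)[C@@H](c1ccc(OCc2ccccc2)cc1)O
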